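**Retrosynthetic overview**

1. The acetate goes on last. The 14-membered carbocycle (second ring formed) is cut at the central C–C single bond of the diene, giving an open chain with a terminal alkyne and a (E)-iodoalkene.
2. The tertiary carbinol comes from chelation-controlled MeMgBr addition to a 2-acyloxolane, whose side chain is made by alkylating a 2-acetyloxolane with a (Z)-iodoallyl bromide (from prop-2-yn-1-ol).
3. Key step: the oxolane (first ring formed) arises by acid-triggered ring expansion of an oxirane in an all-(S) bis-epoxide. The epoxy-alcohol oxygen opens the second epoxide, water opens the epoxonium ion, and periodate then unveils the methyl ketone.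
4. The bis-epoxide comes from an (E,E)-dienynol by one Shi epoxidation. The dienynol comes from pent-4-ynal by Grignard addition, orthoester Claisen rearrangement, reduction/Wittig and reduction.

Assumption: pent-4-ynal, prop-2-yn-1-ol, the stabilised ylide and the L-fructose-derived (ent) Shi ketone are bought.

**Route**

Step 1
Reactants: 1 pent-4-ynal
Product: 2 rac-2-methylhept-1-en-6-yn-3-ol
Conditions: CH2=C(CH3)MgBr (1.15 equiv), THF, −78 → 0 °C; aq. NH4Cl
Reagents that add atoms: prop-1-en-2-ylmagnesium bromide, CC(=C)[Mg]Br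
Why: Grignard 1,2-addition to the aldehyde is far faster at −78 °C than deprotonation of the alkyne; the new carbinol centre is racemic and is erased in step 2.

Step 2
Reactants: 2 rac-2-methylhept-1-en-6-yn-3-ol
Product: 3 methyl (4E)-4-methylnon-4-en-8-ynoate
Conditions: CH3C(OCH3)3 (6 equiv), EtCO2H (0.05 equiv), 125 °C, sealed tube
Reagents that add atoms: trimethyl orthoacetate, CC(OC)(OC)OC
Why: Johnson orthoester Claisen rearrangement through a chair transition state with the butynyl chain equatorial, which sets the (E)-trisubstituted alkene (typically ≥95:5).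

Step 3
Reactants: 3 methyl (4E)-4-methylnon-4-en-8-ynoate
Product: 5 ethyl (2E,6E)-2,6-dimethylundeca-2,6-dien-10-ynoate, via aldehyde 4 (not isolated)
Conditions: iBu2AlH (1.05 equiv), CH2Cl2, −78 °C; then Ph3P=C(CH3)CO2Et (1.5 equiv), −78 → 23 °C
Reagents that add atoms: ethyl 2-(triphenyl-λ5-phosphanylidene)propanoate, CCOC(=O)C(C)=P(c1ccccc1)(c1ccccc1)c1ccccc1
Why: Half-reduction of the ester gives an aluminium hemiacetal that releases aldehyde 4 on warming, and Wittig olefination with the stabilised α-methyl ylide gives the (E)-enoate (>95:5).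

Step 4
Reactants: 5 ethyl (2E,6E)-2,6-dimethylundeca-2,6-dien-10-ynoate
Product: 6 (2E,6E)-2,6-dimethylundeca-2,6-dien-10-yn-1-ol
Conditions: iBu2AlH (2.3 equiv), CH2Cl2, −78 → 0 °C; aq. KNaC4H4O6
Reagents that add atoms: none
Why: 1,2-Reduction of the conjugated ester by the aluminium hydride gives the allylic alcohol without touching the alkenes or the alkyne.

Step 5
Reactants: 6 (2E,6E)-2,6-dimethylundeca-2,6-dien-10-yn-1-ol
Product: 7 [(2S,3S)-3-{2-[(2S,3S)-3-(but-3-yn-1-yl)-2-methyloxiran-2-yl]ethyl}-2-methyloxiran-2-yl]methanol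
Conditions: ent-Shi ketone (1,2:4,5-di-O-isopropylidene-β-L-erythro-2,3-hexodiulo-2,6-pyranose, 0.6 equiv), Oxone (2KHSO5·KHSO4·K2SO4), K2CO3, Bu4NHSO4, MeCN–CH2(OMe)2/aq. Na2B4O7 buffer, pH 10.5, 0 °C
Reagents that add atoms: potassium peroxymonosulfate, [K+].[O-]S(=O)(=O)OO
Why: Shi asymmetric epoxidation: the dioxirane of the L-series ketone attacks both (E)-trisubstituted alkenes from the same face through a spiro transition state (the D-ketone gives R,R epoxides from such alkenes), so all four epoxide carbons become (S); the alkyne is inert.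

Step 6
Reactants: 7 [(2S,3S)-3-{2-[(2S,3S)-3-(but-3-yn-1-yl)-2-methyloxiran-2-yl]ethyl}-2-methyloxiran-2-yl]methanol
Product: 10 1-[(2S,5R)-5-[(1S)-1-hydroxypent-4-yn-1-yl]-5-methyloxolan-2-yl]ethan-1-one, via epoxonium ion 8 (not isolated), via triol 9 (not isolated)
Conditions: (±)-CSA (0.1 equiv), THF–H2O (4:1), 0 → 23 °C; then NaHCO3, NaIO4 (1.5 equiv), 23 °C
Reagents that add atoms: water, O
Why: Key ring expansion by an epoxide-opening cascade: the remote, more basic trisubstituted epoxide is protonated and opened at its tertiary carbon by the oxygen of the inductively deactivated epoxy alcohol (anti attack, inversion at the quaternary centre, O–CH centre retained), water opens epoxonium ion 8 at its tertiary carbon so that the oxirane has become the cis-2,5-disubstituted oxolane 9, and periodate cleaves the 1,2-diol to the methyl ketone.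

Step 7
Reactants: 11 prop-2-yn-1-ol
Product: 13 (2Z)-3-iodo-2-(propan-2-yl)prop-2-en-1-ol, via alkenylmagnesium chelate 12 (not isolated)
Conditions: iPrMgCl (3.0 equiv), CuI (0.1 equiv), THF, −20 → 23 °C; then I2 (2.2 equiv), −40 → 0 °C
Reagents that add atoms: isopropylmagnesium chloride, CC(C)[Mg]Cl; iodine, II
Why: Copper-catalysed anti-carbomagnesiation of the propargylic alkoxide (Duboudin–Jousseaume reaction) puts isopropyl on the internal carbon and magnesium on the terminal carbon cis to CH2O in a five-membered chelate, and iodinolysis with retention gives the (Z)-iodoalkene.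

Step 8
Reactants: 13 (2Z)-3-iodo-2-(propan-2-yl)prop-2-en-1-ol
Product: 14 (1Z)-2-(bromomethyl)-1-iodo-3-methylbut-1-ene
Conditions: PBr3 (0.4 equiv), Et2O, 0 °C
Reagents that add atoms: phosphorus tribromide, BrP(Br)Br
Why: Bromination of the primary allylic alcohol by SN2 displacement of the phosphite ester, with the alkene geometry and the C–I bond untouched.

Step 9
Reactants: 10 1-[(2S,5R)-5-[(1S)-1-hydroxypent-4-yn-1-yl]-5-methyloxolan-2-yl]ethan-1-one; 14 (1Z)-2-(bromomethyl)-1-iodo-3-methylbut-1-ene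
Product: 16 (4E)-1-[(2S,5R)-5-[(1S)-1-hydroxypent-4-yn-1-yl]-5-methyloxolan-2-yl]-5-iodo-4-(propan-2-yl)pent-4-en-1-one, via lithium enolate 15 (not isolated)
Conditions: LiN(iPr)2 (3.3 equiv), THF, −78 °C; then 14 (1.2 equiv), −78 → −30 °C; AcOH, −78 °C
Reagents that add atoms: none
Why: Kinetic enolate alkylation: after the hydroxyl and alkyne protons, the amide base removes a methyl proton, and the enolate displaces the allylic bromide by SN2; no new stereocentre forms and the ring C–H next to the ketone is not touched at low temperature.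

Step 10
Reactants: 16 (4E)-1-[(2S,5R)-5-[(1S)-1-hydroxypent-4-yn-1-yl]-5-methyloxolan-2-yl]-5-iodo-4-(propan-2-yl)pent-4-en-1-one
Product: 17 (2R,5E)-2-[(2S,5R)-5-[(1S)-1-hydroxypent-4-yn-1-yl]-5-methyloxolan-2-yl]-6-iodo-5-(propan-2-yl)hex-5-en-2-ol
Conditions: MeMgBr (4 equiv), CH2Cl2–Et2O, −78 °C; aq. NH4Cl
Reagents that add atoms: methylmagnesium bromide, C[Mg]Br
Why: Chelation-controlled (Cram chelate) Grignard addition: magnesium bridges the ketone and ring oxygens and methyl adds to the carbonyl face on the side of the ring C–H, giving the (R)-tertiary alcohol.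

Step 11
Reactants: 17 (2R,5E)-2-[(2S,5R)-5-[(1S)-1-hydroxypent-4-yn-1-yl]-5-methyloxolan-2-yl]-6-iodo-5-(propan-2-yl)hex-5-en-2-ol
Product: 19 (1R,2S,5E,7E,11R,12S)-1,5,11-trimethyl-8-(propan-2-yl)-15-oxabicyclo[10.2.1]pentadeca-5,7-diene-2,11-diol, via alkenylalane 18 (not isolated)
Conditions: Me3Al (6 equiv), Cp2ZrCl2 (0.5 equiv), ClCH2CH2Cl, 0 → 23 °C; excess Me3Al and solvent removed in vacuo; then THF (0.002 M), ZnCl2 (0.3 equiv), Pd(PPh3)4 (0.2 equiv), 50 °C
Reagents that add atoms: trimethylaluminium, C[Al](C)C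
Why: Proposed new method: Zr-catalysed syn-methylalumination of the terminal alkyne gives the (E)-2-methylalkenylalane 18, whose alkenyl group passes through zinc to the alkenylpalladium iodide formed by oxidative addition of zerovalent palladium into the (E)-iodoalkene, and reductive elimination closes the 14-membered ring at the diene single bond with retention at both alkenes; the closest known chemistry is the intermolecular one-pot carboalumination/alkenyl–alkenyl Negishi coupling and macrocyclic Stille and Suzuki diene couplings, and the ring-closing version on a free diol is, to my knowledge, not reported.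

Step 12
Reactants: 19 (1R,2S,5E,7E,11R,12S)-1,5,11-trimethyl-8-(propan-2-yl)-15-oxabicyclo[10.2.1]pentadeca-5,7-diene-2,11-diol
Product: 20 (1R,2S,5E,7E,11R,12S)-11-hydroxy-1,5,11-trimethyl-8-(propan-2-yl)-15-oxabicyclo[10.2.1]pentadeca-5,7-dien-2-yl acetate
Conditions: Ac2O (1.5 equiv), pyridine, DMAP (0.1 equiv), CH2Cl2, 0 → 23 °C
Reagents that add atoms: acetic anhydride, CC(=O)OC(C)=O
Why: DMAP-catalysed acylation acetylates only the secondary alcohol; the tertiary alcohol is inert under these conditions.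

**Compound list**

1 | pent-4-ynal | O=CCCC#C | starting material
2 | rac-2-methylhept-1-en-6-yn-3-ol | CC(=C)C(O)CCC#C | intermediate
3 | methyl (4E)-4-methylnon-4-en-8-ynoate | COC(=O)CC/C(C)=C/CCC#C | intermediate
4 | (4E)-4-methylnon-4-en-8-ynal | O=CCC/C(C)=C/CCC#C | intermediate
5 | ethyl (2E,6E)-2,6-dimethylundeca-2,6-dien-10-ynoate | CCOC(=O)/C(C)=C/CC/C(C)=C/CCC#C | intermediate
6 | (2E,6E)-2,6-dimethylundeca-2,6-dien-10-yn-1-ol | OC/C(C)=C/CC/C(C)=C/CCC#C | intermediate
7 | [(2S,3S)-3-{2-[(2S,3S)-3-(but-3-yn-1-yl)-2-methyloxiran-2-yl]ethyl}-2-methyloxiran-2-yl]methanol | OC[C@]1(C)O[C@H]1CC[C@]2(C)O[C@H]2CCC#C | intermediate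
8 | epoxonium ion (1-oxoniabicyclo[3.1.0]hexane core; ring oxygen bonded to the CH, the C(CH3)CH2OH carbon and the new quaternary carbon) | OC[C@]1(C)[O+]2[C@H]1CC[C@]2(C)[C@@H](O)CCC#C | intermediate
9 | (2R)-2-[(2S,5R)-5-[(1S)-1-hydroxypent-4-yn-1-yl]-5-methyloxolan-2-yl]propane-1,2-diol | OC[C@@](C)(O)[C@@H]1CC[C@@](C)(O1)[C@@H](O)CCC#C | intermediate
10 | 1-[(2S,5R)-5-[(1S)-1-hydroxypent-4-yn-1-yl]-5-methyloxolan-2-yl]ethan-1-one | CC(=O)[C@@H]1CC[C@@](C)(O1)[C@@H](O)CCC#C | intermediate
11 | prop-2-yn-1-ol | OCC#C | starting material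
12 | 4-(propan-2-yl)-2,5-dihydro-1,2-oxamagnesole (cyclic alkenylmagnesium alkoxide) | CC(C)C1=C[Mg]OC1 | intermediate
13 | (2Z)-3-iodo-2-(propan-2-yl)prop-2-en-1-ol | OC/C(=C\I)C(C)C | intermediate
14 | (1Z)-2-(bromomethyl)-1-iodo-3-methylbut-1-ene | BrC/C(=C\I)C(C)C | intermediate
15 | trilithium enolate/alkoxide/acetylide of 10 | [Li+].[Li+].[Li+].C=C([O-])[C@@H]1CC[C@@](C)(O1)[C@@H]([O-])CCC#[C-] | intermediate
16 | (4E)-1-[(2S,5R)-5-[(1S)-1-hydroxypent-4-yn-1-yl]-5-methyloxolan-2-yl]-5-iodo-4-(propan-2-yl)pent-4-en-1-one | I/C=C(\CCC(=O)[C@@H]1CC[C@@](C)(O1)[C@@H](O)CCC#C)C(C)C | intermediate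
17 | (2R,5E)-2-[(2S,5R)-5-[(1S)-1-hydroxypent-4-yn-1-yl]-5-methyloxolan-2-yl]-6-iodo-5-(propan-2-yl)hex-5-en-2-ol | I/C=C(\CC[C@@](C)(O)[C@@H]1CC[C@@](C)(O1)[C@@H](O)CCC#C)C(C)C | intermediate
18 | (E)-alkenyl(dimethyl)alane of 17, both hydroxyls as dimethylaluminium alkoxides | I/C=C(\CC[C@@](C)(O[Al](C)C)[C@@H]1CC[C@@](C)(O1)[C@@H](O[Al](C)C)CC/C(C)=C/[Al](C)C)C(C)C | intermediate
19 | (1R,2S,5E,7E,11R,12S)-1,5,11-trimethyl-8-(propan-2-yl)-15-oxabicyclo[10.2.1]pentadeca-5,7-diene-2,11-diol | O[C@H]1CC/C(C)=C/C=C(/C(C)C)CC[C@@](C)(O)[C@@H]2CC[C@@]1(C)O2 | intermediate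
20 | (1R,2S,5E,7E,11R,12S)-11-hydroxy-1,5,11-trimethyl-8-(propan-2-yl)-15-oxabicyclo[10.2.1]pentadeca-5,7-dien-2-yl acetate | CC(=O)O[C@H]1CC/C(C)=C/C=C(/C(C)C)CC[C@@](C)(O)[C@@H]2CC[C@@]1(C)O2 | target

**Step count**

Total: 12 steps. Longest linear sequence: 10 steps (steps 1–6 and 9–12); steps 7–8 make the iodoallyl bromide.

**Three steps most likely to fail**

Step 6 (ring-expansion cascade). The risks are activation of the wrong epoxide or direct hydrolysis, which would give oxane or trans-oxolane isomers. The fallback sets out from 3 and comes back at 10; it closes the oxolane with a free hydroxyl instead of an epoxide oxygen. Ester 3 is reduced with iBu2AlH and aldehyde 4 is isolated. CH2=C(CH3)MgBr then gives rac-(6E)-2,6-dimethylundeca-1,6-dien-10-yn-3-ol F1. Sharpless kinetic resolution (Ti(OiPr)4, D-(−)-diisopropyl tartrate, tBuOOH, CH2Cl2, −20 °C, about 55% conversion) leaves (3S,6E)-2,6-dimethylundeca-1,6-dien-10-yn-3-ol F2. Shi epoxidation of the trisubstituted alkene with the same L-series ketone, followed by CSA, gives (1S)-1-[(2R,5S)-2-methyl-5-(prop-1-en-2-yl)oxolan-2-yl]pent-4-yn-1-ol F3 by 5-exo attack of the hydroxyl at the tertiary epoxide carbon with inversion. Ozonolysis of the isopropenyl group (O3, CH2Cl2–MeOH, −78 °C; Me2S) gives 10.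

Step 9 (alkylation through a trianion). The risks are polyalkylation, alkylation at the acetylide, or epimerisation next to the ketone. The fallback sets out from 10 and comes back at 16; it uses a metallated hydrazone instead of the enolate. Ketone 10 is condensed with H2NN(CH3)2 to (1S)-1-[(2R,5S)-5-[1-(2,2-dimethylhydrazinylidene)ethyl]-2-methyloxolan-2-yl]pent-4-yn-1-ol F4. Deprotonation with LiN(iPr)2 (3.3 equiv, THF, −78 °C) at the methyl group and alkylation of the azaenolate with 14 give (1S)-1-[(2R,5S)-5-[(4E)-1-(2,2-dimethylhydrazinylidene)-5-iodo-4-(propan-2-yl)pent-4-en-1-yl]-2-methyloxolan-2-yl]pent-4-yn-1-ol F5. Hydrolysis with aqueous oxalic acid gives 16.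

Step 11 (proposed new ring closure). The risks are methyl transfer from aluminium to the iodoalkene and oligomerisation at the dilution needed. The fallback sets out from 17 and comes back at 19; it uses known chemistry only. The same methylalumination is run, and the alkenyl group is then moved to boron with 2-methoxy-4,4,5,5-tetramethyl-1,3,2-dioxaborolane to give the isolable (2R,5E)-2-[(2S,5R)-5-[(1S,4E)-1-hydroxy-4-methyl-5-(4,4,5,5-tetramethyl-1,3,2-dioxaborolan-2-yl)pent-4-en-1-yl]-5-methyloxolan-2-yl]-6-iodo-5-(propan-2-yl)hex-5-en-2-ol F6. Intramolecular Suzuki–Miyaura coupling (Pd(dppf)Cl2, Cs2CO3, THF–H2O, 0.002 M, 60 °C) then gives 19.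

**Further compounds**

F1 | step 6 | rac-(6E)-2,6-dimethylundeca-1,6-dien-10-yn-3-ol | C=C(C)C(O)CC/C(C)=C/CCC#C
F2 | step 6 | (3S,6E)-2,6-dimethylundeca-1,6-dien-10-yn-3-ol | C=C(C)[C@@H](O)CC/C(C)=C/CCC#C
F3 | step 6 | (1S)-1-[(2R,5S)-2-methyl-5-(prop-1-en-2-yl)oxolan-2-yl]pent-4-yn-1-ol | C=C(C)[C@@H]1CC[C@@](C)(O1)[C@@H](O)CCC#C
F4 | step 9 | (1S)-1-[(2R,5S)-5-[1-(2,2-dimethylhydrazinylidene)ethyl]-2-methyloxolan-2-yl]pent-4-yn-1-ol | CC(=NN(C)C)[C@@H]1CC[C@@](C)(O1)[C@@H](O)CCC#C
F5 | step 9 | (1S)-1-[(2R,5S)-5-[(4E)-1-(2,2-dimethylhydrazinylidene)-5-iodo-4-(propan-2-yl)pent-4-en-1-yl]-2-methyloxolan-2-yl]pent-4-yn-1-ol | I/C=C(\CCC(=NN(C)C)[C@@H]1CC[C@@](C)(O1)[C@@H](O)CCC#C)C(C)C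
F6 | step 11 | (2R,5E)-2-[(2S,5R)-5-[(1S,4E)-1-hydroxy-4-methyl-5-(4,4,5,5-tetramethyl-1,3,2-dioxaborolan-2-yl)pent-4-en-1-yl]-5-methyloxolan-2-yl]-6-iodo-5-(propan-2-yl)hex-5-en-2-ol | I/C=C(\CC[C@@](C)(O)[C@@H]1CC[C@@](C)(O1)[C@@H](O)CC/C(C)=C/B1OC(C)(C)C(C)(C)O1)C(C)C
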